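**Retrosynthetic overview**

- The target is (7R,8S,7'R,8'S)-syringaresinol carrying three erythro guaiacylglycerol β-aryl ether arms: arm E on one syringyl oxygen, arm B on the other, and arm A on the phenol of arm B. Each arm is cut at its C7–C8 bond (auxiliary-controlled anti aldol of an aryloxyacetyl imide with O-silyl vanillin) and at its ArO–CH2 bond (phenol alkylation).
- The strategy rests on the four contiguous stereocentres C7, C8, C8', C7' of the cis-fused 3,7-dioxabicyclo[3.3.0]octane core. They are traced back to an achiral, stereolabile diethyl 2,3-diaroylsuccinate in which C7 and C7' are aryl ketones and C8 and C8' are enolisable methines, each flanked by a ketone and an ester.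
- Key disconnection: the two lactone O–C9' and O–C9 bonds together with the two carbinol centres, made in one two-fold dynamic kinetic transfer hydrogenation with in situ lactonisation. The succinate C8–C8' bond comes from alkylation of the sodium enolate of the aroylacetate (from acetosyringone) with its own α-bromo derivative.
- Ring order: lactone ring 1, then lactone ring 2 (key step); both are opened by LiAlH4 and re-closed as the two tetrahydrofuran rings at the primary carbons. C2 symmetry is kept through a double aldol (arms B and E together) and broken late by statistical mono-desilylation before arm A is built.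

Key step: step 5

Remark: lignan numbering is used (C7 benzylic, C8, C9 per C6C3 unit, primes for the second syringyl unit). Arms B and E are (7S,8R) and arm A is (7R,8S), all erythro (anti in the aldol sense). The auxiliary enantiomer for each aldol is assigned on the assumption of a chelated magnesium Z-enolate, with the aldehyde on the face remote from the benzyl group.

**Route**

Step 1
Reactants: 1 acetosyringone; 2 benzyl bromide
Product: 3 1-(4-benzyloxy-3,5-dimethoxyphenyl)ethanone
Conditions: K2CO3, DMF, 60 °C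
Reagents that add atoms: none
Why: Williamson ether synthesis in which the phenoxide of the acidic 4-hydroxyl displaces bromide from the benzylic halide, giving a protecting group that tolerates every step up to the hydrogenolysis.

Step 2
Reactants: 3 1-(4-benzyloxy-3,5-dimethoxyphenyl)ethanone; 4 diethyl carbonate
Product: 5 ethyl 3-(4-benzyloxy-3,5-dimethoxyphenyl)-3-oxopropanoate
Conditions: NaH (2.2 equiv), THF, reflux; then AcOH
Reagents that add atoms: none
Why: Crossed Claisen condensation in which the methyl ketone enolate is ethoxycarbonylated by the non-enolisable carbonate, the equilibrium being pulled over by deprotonation of the β-keto ester formed.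

Step 3
Reactants: 5 ethyl 3-(4-benzyloxy-3,5-dimethoxyphenyl)-3-oxopropanoate (one half of the batch)
Product: 6 ethyl 2-bromo-3-(4-benzyloxy-3,5-dimethoxyphenyl)-3-oxopropanoate (racemic)
Conditions: NBS (1.0 equiv), Mg(ClO4)2 (10 mol %), MeCN, 0 °C → rt, dark
Reagents that add atoms: N-bromosuccinimide, O=C1CCC(=O)N1Br
Why: Electrophilic α-bromination of a 1,3-dicarbonyl compound, in which the magnesium-chelated enol of the β-keto ester takes up Br+ from NBS far faster than the acyl-deactivated arene does, and one equivalent of reagent under non-basic conditions should stop at the monobromide without premature self-coupling.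

Step 4
Reactants: 5 ethyl 3-(4-benzyloxy-3,5-dimethoxyphenyl)-3-oxopropanoate (other half of the batch, 1.0 equiv); 6 ethyl 2-bromo-3-(4-benzyloxy-3,5-dimethoxyphenyl)-3-oxopropanoate (1.0 equiv)
Product: 7 diethyl 2,3-bis(4-benzyloxy-3,5-dimethoxybenzoyl)butanedioate (stereolabile meso/dl mixture)
Conditions: 5, NaH (1.0 equiv), THF, 0 °C; then 6 added slowly, 0 °C → rt; aq. NH4Cl
Reagents that add atoms: none
Why: C-alkylation of a stabilised β-keto ester enolate by a doubly activated secondary bromide, the classical way to 2,3-diacylsuccinic esters; a competing halophilic bromine transfer between the two partners is degenerate and leads to the same product, and no stereocontrol is needed because both new centres stay enolisable.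

Step 5
Reactants: 7 diethyl 2,3-bis(4-benzyloxy-3,5-dimethoxybenzoyl)butanedioate
Product: 11 (1R,2R,5R,6R)-2,6-bis(4-benzyloxy-3,5-dimethoxyphenyl)-3,7-dioxabicyclo[3.3.0]octane-4,8-dione (both aryl groups exo), via hydroxy keto diester 8 (not isolated), via keto lactone 9 (not isolated), via hydroxy lactone ester 10 (not isolated)
Conditions: RuCl(p-cymene)[(R,R)-TsDPEN] (5 mol %), HCO2H/Et3N (5:2), DMF, 40 °C; then 60 °C
Reagents that add atoms: none
Why: Proposed new method: formate loads the 16-electron Ru amide with hydride and the Ru–H/N–H pair delivers hydride and proton to each aryl ketone through the outer-sphere six-membered transition state, while Et3N keeps every methine that still stands next to an unreduced ketone epimerising through its enol; the closest known reaction type is the dynamic kinetic asymmetric transfer hydrogenation of α-substituted β-keto esters with spontaneous γ-lactonisation, here run twice in one 2,3-diaroylsuccinate. C7 and C7' are set (R) by the (R,R)-TsDPEN ligand (aryl ketone model, aryl group under the η6-arene), and since both carbinols come from the same catalyst-controlled event a facial error should end up in a separable exo,endo diastereomer and not in the enantiomer. C8 is labile only until C7 is reduced and is therefore fixed in the first hydride transfer, which must be syn (as in syn-selective dynamic reductions of α-alkyl β-keto esters and amides); the C7 hydroxyl of 8 then closes ring 1 by 5-exo-trig acyl substitution at the C9' ester carried by C8' (the ester on C8 itself could only give a β-lactone), giving the trans-aryl/ester lactone 9. In 9 only C8' (α-aroyl lactone) still epimerises, the second (R)-selective syn reduction should consume the epimer with the aroyl group cis to the C8 ester to give 10, and its C7' hydroxyl closes ring 2 by the same 5-exo-trig mode at the C9 ester, which is geometrically possible only for the cis-fused bicycle. The step thus needs (R) facial selectivity at two ketones and syn selectivity at two α-carbons: the first is secured by the two conjugated aryl ketones, the second by the polar carbonyl on each α-carbon together with the ring-closure filter, because material reduced in the anti sense cannot form a dilactone without an endo aryl group and remains a hydroxy ester of different polarity.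

Step 6
Reactants: 11 (1R,2R,5R,6R)-dilactone
Product: 12 (1R,2S,3S,4R)-1,4-bis(4-benzyloxy-3,5-dimethoxyphenyl)-2,3-bis(hydroxymethyl)butane-1,4-diol
Conditions: LiAlH4, THF, 0 °C → rt; then H2O, 15% aq. NaOH
Reagents that add atoms: none
Why: LiAlH4 reduction of both γ-lactones to 1,4-diols, in which the C7–O and C7'–O bonds are untouched and reduction outruns enolisation at C8 and C8', so all four stereocentres are carried over.

Step 7
Reactants: 12 (1R,2S,3S,4R)-tetraol
Product: 14 (7R,8S,7'R,8'S)-4,4'-di-O-benzylsyringaresinol, via bis-mesylate 13 (not isolated)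
Conditions: MsCl (2.1 equiv), pyridine, 0 °C → rt
Reagents that add atoms: methanesulfonyl chloride, CS(=O)(=O)Cl (its atoms appear only in intermediate 13)
Why: Fast sulfonylation of both unhindered primary hydroxyls followed by double intramolecular Williamson etherification (5-exo-tet), the C7 hydroxyl displacing the mesylate at C9' and the C7' hydroxyl that at C9, so that substitution occurs only at CH2, the configuration at C7, C8, C8' and C7' is retained and the cis-fused furofuran with exo aryl groups should result.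

Step 8
Reactants: 14 (7R,8S,7'R,8'S)-4,4'-di-O-benzylsyringaresinol
Product: 15 (7R,8S,7'R,8'S)-syringaresinol
Conditions: H2 (1 atm), 10% Pd/C, EtOAc/EtOH, rt
Reagents that add atoms: none
Why: Catalytic hydrogenolysis of the two aryl benzyl ethers, which under neutral conditions at one atmosphere is much faster than cleavage of the dialkyl benzylic C–O bonds of the furofuran.

Step 9
Reactants: 16 (R)-4-benzyloxazolidin-2-one; 17 bromoacetyl bromide
Product: 18 (R)-4-benzyl-3-(bromoacetyl)oxazolidin-2-one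
Conditions: n-BuLi, THF, −78 °C; then 17, −78 → 0 °C
Reagents that add atoms: none
Why: N-acylation of the lithiated oxazolidinone, the acyl bromide reacting at carbonyl far faster than at the CH2Br carbon at −78 °C, with the auxiliary stereocentre not involved.

Step 10
Reactants: 15 (7R,8S,7'R,8'S)-syringaresinol; 18 (R)-4-benzyl-3-(bromoacetyl)oxazolidin-2-one (2.2 equiv)
Product: 19 4,4'-di-O-{2-[(4R)-4-benzyl-2-oxooxazolidin-3-yl]-2-oxoethyl}syringaresinol (bis-imide)
Conditions: K2CO3, acetone, 40 °C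
Reagents that add atoms: none
Why: Two-fold Williamson etherification in which the hindered 2,6-dimethoxyphenoxides are matched with an exceptionally SN2-reactive α-bromo imide, carbonate being too weak to enolise or cleave the imide.

Step 11
Reactants: 20 vanillin
Product: 21 4-(tert-butyldimethylsilyloxy)-3-methoxybenzaldehyde
Conditions: TBSCl, imidazole, DMF, rt
Reagents that add atoms: tert-butyldimethylsilyl chloride, CC(C)(C)[Si](C)(C)Cl
Why: Imidazole-promoted silylation of the phenol, giving a non-enolisable aldehyde whose aryl silyl ether tolerates amine base, LiBH4 and alkyl silylation and is removable by fluoride.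

Step 12
Reactants: 19 bis-imide; 21 4-(tert-butyldimethylsilyloxy)-3-methoxybenzaldehyde (3 equiv)
Product: 23 4,4'-bis-O-{(2S,3S)-1-[(4R)-4-benzyl-2-oxooxazolidin-3-yl]-3-hydroxy-3-[4-(tert-butyldimethylsilyloxy)-3-methoxyphenyl]-1-oxopropan-2-yl}syringaresinol (bis anti-aldol adduct), via bis-TMS ether 22 (not isolated)
Conditions: MgCl2 (0.4 equiv), Et3N, TMSCl, EtOAc, rt; then citric acid, MeOH, rt
Reagents that add atoms: chlorotrimethylsilane, C[Si](C)(C)Cl (its atoms appear only in intermediate 22)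
Why: Evans magnesium halide-catalysed direct anti-aldol reaction run at both imides, in which soft enolisation of the Mg-chelated imide gives the Z-enolate that adds to the aryl aldehyde through a boat transition state on the face remote from the benzyl group of the (R)-auxiliary, so that C8 and C7 of arms B and E are set by the auxiliary in the anti (erythro) sense while silylation of the aldolate by TMSCl makes the addition irreversible and mild acidic methanolysis then removes the TMS groups.

Step 13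
Reactants: 23 bis anti-aldol adduct
Product: 24 4,4'-bis-O-{(1S,2R)-1,3-dihydroxy-1-[4-(tert-butyldimethylsilyloxy)-3-methoxyphenyl]propan-2-yl}syringaresinol (erythro,erythro tetraol)
Conditions: LiBH4, H2O (2 equiv), THF, 0 °C
Reagents that add atoms: none
Why: Reductive cleavage of the N-acyloxazolidinones by hydride attack at the more electrophilic exocyclic carbonyl, which gives the primary alcohols, returns the auxiliary and does not enolise C8.

Step 14
Reactants: 24 erythro,erythro tetraol
Product: 25 tetrakis(O-tert-butyldimethylsilyl) ether of 24 at the four aliphatic hydroxyls (six TBS groups in all)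
Conditions: TBSOTf, 2,6-lutidine, CH2Cl2, −78 → 0 °C
Reagents that add atoms: tert-butyldimethylsilyl trifluoromethanesulfonate, CC(C)(C)[Si](C)(C)OS(=O)(=O)C(F)(F)F
Why: Exhaustive silylation of primary and secondary benzylic hydroxyls with the silyl triflate and a hindered pyridine base, under buffered low-temperature conditions that should not ionise the benzylic positions.

Step 15
Reactants: 25 hexa-TBS compound
Product: 26 mono-phenol (25 lacking the aryl TBS group on the guaiacyl ring of arm B)
Conditions: Bu4NF (1.0 equiv), AcOH (1.0 equiv), THF, −20 → 0 °C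
Reagents that add atoms: none
Why: Fluoride cleaves aryl silyl ethers much faster than alkyl ones because phenoxide is the better leaving group, so one equivalent of buffered fluoride on the C2-symmetric substrate should give the mono-phenol as the main component of a statistical mixture from which unreacted 25 is recovered.

Step 16
Reactants: 27 (S)-4-benzyloxazolidin-2-one; 17 bromoacetyl bromide
Product: 28 (S)-4-benzyl-3-(bromoacetyl)oxazolidin-2-one
Conditions: n-BuLi, THF, −78 °C; then 17, −78 → 0 °C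
Reagents that add atoms: none
Why: The same N-acylation of a lithiated oxazolidinone as in step 9, with the enantiomeric auxiliary.

Step 17
Reactants: 26 mono-phenol; 28 (S)-4-benzyl-3-(bromoacetyl)oxazolidin-2-one
Product: 29 mono-imide (26 O-alkylated at the free phenol with the 2-[(4S)-4-benzyl-2-oxooxazolidin-3-yl]-2-oxoethyl group)
Conditions: K2CO3, acetone, rt
Reagents that add atoms: none
Why: Williamson etherification of the single free guaiacyl phenol by the reactive α-bromo imide, dry carbonate in acetone leaving the alkyl and aryl silyl ethers intact.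

Step 18
Reactants: 29 mono-imide; 21 4-(tert-butyldimethylsilyloxy)-3-methoxybenzaldehyde
Product: 31 anti-aldol adduct (arm A as the (2R,3R)-3-hydroxy-3-aryl-1-oxo-1-[(4S)-auxiliary]propan-2-yl group), via TMS ether 30 (not isolated)
Conditions: MgCl2 (0.2 equiv), Et3N, TMSCl, EtOAc, rt; then citric acid, MeOH, rt
Reagents that add atoms: chlorotrimethylsilane, C[Si](C)(C)Cl (its atoms appear only in intermediate 30)
Why: The same magnesium halide-catalysed anti-aldol reaction as in step 12, the (S)-auxiliary now directing the aldehyde to the opposite enolate face so that C8 and C7 of arm A are set in the (7R,8S) erythro sense independently of the remote stereocentres.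

Step 19
Reactants: 31 anti-aldol adduct
Product: 32 hexa-TBS diol (arm A as the (1R,2S)-1,3-dihydroxy-1-arylpropan-2-yl group)
Conditions: LiBH4, H2O (2 equiv), THF, 0 °C
Reagents that add atoms: none
Why: LiBH4 reductive removal of the oxazolidinone as in step 13, leaving the silyl ethers untouched.

Step 20
Reactants: 32 hexa-TBS diol
Product: 33 CNP0316493.2 (target)
Conditions: Bu4NF (8 equiv), AcOH (8 equiv), THF, 0 °C → rt
Reagents that add atoms: none
Why: Fluoride-mediated global desilylation of the four alkyl and two aryl silyl ethers, acetic acid buffering the medium so that the liberated p-hydroxybenzylic alcohols should neither form quinone methides nor epimerise at C7.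

**Compound list**

1 | acetosyringone | CC(=O)c1cc(OC)c(O)c(OC)c1 | starting material
2 | benzyl bromide | BrCc1ccccc1 | starting material
3 | 1-(4-benzyloxy-3,5-dimethoxyphenyl)ethanone | CC(=O)c1cc(OC)c(OCc2ccccc2)c(OC)c1 | intermediate
4 | diethyl carbonate | CCOC(=O)OCC | starting material
5 | ethyl 3-(4-benzyloxy-3,5-dimethoxyphenyl)-3-oxopropanoate | CCOC(=O)CC(=O)c1cc(OC)c(OCc2ccccc2)c(OC)c1 | intermediate
6 | ethyl 2-bromo-3-(4-benzyloxy-3,5-dimethoxyphenyl)-3-oxopropanoate (racemic) | CCOC(=O)C(Br)C(=O)c1cc(OC)c(OCc2ccccc2)c(OC)c1 | intermediate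
7 | diethyl 2,3-bis(4-benzyloxy-3,5-dimethoxybenzoyl)butanedioate (stereolabile meso/dl mixture) | CCOC(=O)C(C(=O)c1cc(OC)c(OCc2ccccc2)c(OC)c1)C(C(=O)OCC)C(=O)c1cc(OC)c(OCc2ccccc2)c(OC)c1 | intermediate
8 | diethyl (2R)-2-[(R)-(4-benzyloxy-3,5-dimethoxyphenyl)(hydroxy)methyl]-3-(4-benzyloxy-3,5-dimethoxybenzoyl)butanedioate (C3 labile) | COc1cc(cc(OC)c1OCc1ccccc1)[C@H](O)[C@H](C(=O)OCC)C(C(=O)OCC)C(=O)c1cc(OC)c(OCc2ccccc2)c(OC)c1 | intermediate (not isolated)
9 | ethyl (2R,3R)-2-(4-benzyloxy-3,5-dimethoxyphenyl)-4-(4-benzyloxy-3,5-dimethoxybenzoyl)-5-oxooxolane-3-carboxylate (C4 labile) | COc1cc(cc(OC)c1OCc1ccccc1)[C@@H]1OC(=O)C(C(=O)c2cc(OC)c(OCc3ccccc3)c(OC)c2)[C@H]1C(=O)OCC | intermediate (not isolated)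
10 | ethyl (2R,3R,4R)-2-(4-benzyloxy-3,5-dimethoxyphenyl)-4-[(R)-(4-benzyloxy-3,5-dimethoxyphenyl)(hydroxy)methyl]-5-oxooxolane-3-carboxylate | COc1cc(cc(OC)c1OCc1ccccc1)[C@@H]1OC(=O)[C@@H]([C@@H](O)c2cc(OC)c(OCc3ccccc3)c(OC)c2)[C@H]1C(=O)OCC | intermediate (not isolated)
11 | (1R,2R,5R,6R)-2,6-bis(4-benzyloxy-3,5-dimethoxyphenyl)-3,7-dioxabicyclo[3.3.0]octane-4,8-dione (exo,exo) | COc1cc(cc(OC)c1OCc1ccccc1)[C@@H]1OC(=O)[C@@H]2[C@H]1C(=O)O[C@H]2c1cc(OC)c(OCc2ccccc2)c(OC)c1 | intermediate
12 | (1R,2S,3S,4R)-1,4-bis(4-benzyloxy-3,5-dimethoxyphenyl)-2,3-bis(hydroxymethyl)butane-1,4-diol | COc1cc(cc(OC)c1OCc1ccccc1)[C@H](O)[C@H](CO)[C@@H](CO)[C@@H](O)c1cc(OC)c(OCc2ccccc2)c(OC)c1 | intermediate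
13 | bis(methanesulfonate) of the two primary hydroxyls of 12 | COc1cc(cc(OC)c1OCc1ccccc1)[C@H](O)[C@H](COS(C)(=O)=O)[C@@H](COS(C)(=O)=O)[C@@H](O)c1cc(OC)c(OCc2ccccc2)c(OC)c1 | intermediate (not isolated)
14 | (7R,8S,7'R,8'S)-4,4'-di-O-benzylsyringaresinol, i.e. (1R,3aS,4R,6aS)-1,4-bis(4-benzyloxy-3,5-dimethoxyphenyl)tetrahydro-1H,3H-furo[3,4-c]furan | COc1cc(cc(OC)c1OCc1ccccc1)[C@@H]1OC[C@@H]2[C@H]1CO[C@H]2c1cc(OC)c(OCc2ccccc2)c(OC)c1 | intermediate
15 | (7R,8S,7'R,8'S)-syringaresinol | COc1cc(cc(OC)c1O)[C@@H]1OC[C@@H]2[C@H]1CO[C@H]2c1cc(OC)c(O)c(OC)c1 | intermediate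
16 | (R)-4-benzyloxazolidin-2-one | O=C1N[C@H](Cc2ccccc2)CO1 | starting material
17 | bromoacetyl bromide | BrCC(Br)=O | starting material
18 | (R)-4-benzyl-3-(bromoacetyl)oxazolidin-2-one | O=C(CBr)N1[C@H](Cc2ccccc2)COC1=O | intermediate
19 | 4,4'-di-O-{2-[(4R)-4-benzyl-2-oxooxazolidin-3-yl]-2-oxoethyl}syringaresinol | COc1cc(cc(OC)c1OCC(=O)N1[C@H](Cc2ccccc2)COC1=O)[C@@H]1OC[C@@H]2[C@H]1CO[C@H]2c1cc(OC)c(OCC(=O)N2[C@H](Cc3ccccc3)COC2=O)c(OC)c1 | intermediate
20 | vanillin | COc1cc(C=O)ccc1O | starting material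
21 | 4-(tert-butyldimethylsilyloxy)-3-methoxybenzaldehyde | COc1cc(C=O)ccc1O[Si](C)(C)C(C)(C)C | intermediate
22 | bis(O-trimethylsilyl) ether of 23 | COc1cc(cc(OC)c1O[C@H](C(=O)N1[C@H](Cc2ccccc2)COC1=O)[C@@H](O[Si](C)(C)C)c1ccc(O[Si](C)(C)C(C)(C)C)c(OC)c1)[C@@H]1OC[C@@H]2[C@H]1CO[C@H]2c1cc(OC)c(O[C@H](C(=O)N2[C@H](Cc3ccccc3)COC2=O)[C@@H](O[Si](C)(C)C)c2ccc(O[Si](C)(C)C(C)(C)C)c(OC)c2)c(OC)c1 | intermediate (not isolated)
23 | 4,4'-bis-O-{(2S,3S)-1-[(4R)-4-benzyl-2-oxooxazolidin-3-yl]-3-hydroxy-3-[4-(tert-butyldimethylsilyloxy)-3-methoxyphenyl]-1-oxopropan-2-yl}syringaresinol | COc1cc(cc(OC)c1O[C@H](C(=O)N1[C@H](Cc2ccccc2)COC1=O)[C@@H](O)c1ccc(O[Si](C)(C)C(C)(C)C)c(OC)c1)[C@@H]1OC[C@@H]2[C@H]1CO[C@H]2c1cc(OC)c(O[C@H](C(=O)N2[C@H](Cc3ccccc3)COC2=O)[C@@H](O)c2ccc(O[Si](C)(C)C(C)(C)C)c(OC)c2)c(OC)c1 | intermediate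
24 | 4,4'-bis-O-{(1S,2R)-1,3-dihydroxy-1-[4-(tert-butyldimethylsilyloxy)-3-methoxyphenyl]propan-2-yl}syringaresinol | COc1cc(cc(OC)c1O[C@H](CO)[C@@H](O)c1ccc(O[Si](C)(C)C(C)(C)C)c(OC)c1)[C@@H]1OC[C@@H]2[C@H]1CO[C@H]2c1cc(OC)c(O[C@H](CO)[C@@H](O)c2ccc(O[Si](C)(C)C(C)(C)C)c(OC)c2)c(OC)c1 | intermediate
25 | tetrakis(O-tert-butyldimethylsilyl) ether of 24 at the four aliphatic hydroxyls | COc1cc(cc(OC)c1O[C@H](CO[Si](C)(C)C(C)(C)C)[C@@H](O[Si](C)(C)C(C)(C)C)c1ccc(O[Si](C)(C)C(C)(C)C)c(OC)c1)[C@@H]1OC[C@@H]2[C@H]1CO[C@H]2c1cc(OC)c(O[C@H](CO[Si](C)(C)C(C)(C)C)[C@@H](O[Si](C)(C)C(C)(C)C)c2ccc(O[Si](C)(C)C(C)(C)C)c(OC)c2)c(OC)c1 | intermediate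
26 | mono-phenol: 25 with the guaiacyl oxygen of arm B free | COc1cc(cc(OC)c1O[C@H](CO[Si](C)(C)C(C)(C)C)[C@@H](O[Si](C)(C)C(C)(C)C)c1ccc(O)c(OC)c1)[C@@H]1OC[C@@H]2[C@H]1CO[C@H]2c1cc(OC)c(O[C@H](CO[Si](C)(C)C(C)(C)C)[C@@H](O[Si](C)(C)C(C)(C)C)c2ccc(O[Si](C)(C)C(C)(C)C)c(OC)c2)c(OC)c1 | intermediate
27 | (S)-4-benzyloxazolidin-2-one | O=C1N[C@@H](Cc2ccccc2)CO1 | starting material
28 | (S)-4-benzyl-3-(bromoacetyl)oxazolidin-2-one | O=C(CBr)N1[C@@H](Cc2ccccc2)COC1=O | intermediate
29 | mono-imide: 26 O-alkylated at the free phenol with the 2-[(4S)-4-benzyl-2-oxooxazolidin-3-yl]-2-oxoethyl group | COc1cc(cc(OC)c1O[C@H](CO[Si](C)(C)C(C)(C)C)[C@@H](O[Si](C)(C)C(C)(C)C)c1ccc(OCC(=O)N2[C@@H](Cc3ccccc3)COC2=O)c(OC)c1)[C@@H]1OC[C@@H]2[C@H]1CO[C@H]2c1cc(OC)c(O[C@H](CO[Si](C)(C)C(C)(C)C)[C@@H](O[Si](C)(C)C(C)(C)C)c2ccc(O[Si](C)(C)C(C)(C)C)c(OC)c2)c(OC)c1 | intermediate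
30 | O-trimethylsilyl ether of 31 | COc1cc(cc(OC)c1O[C@H](CO[Si](C)(C)C(C)(C)C)[C@@H](O[Si](C)(C)C(C)(C)C)c1ccc(O[C@@H](C(=O)N2[C@@H](Cc3ccccc3)COC2=O)[C@H](O[Si](C)(C)C)c2ccc(O[Si](C)(C)C(C)(C)C)c(OC)c2)c(OC)c1)[C@@H]1OC[C@@H]2[C@H]1CO[C@H]2c1cc(OC)c(O[C@H](CO[Si](C)(C)C(C)(C)C)[C@@H](O[Si](C)(C)C(C)(C)C)c2ccc(O[Si](C)(C)C(C)(C)C)c(OC)c2)c(OC)c1 | intermediate (not isolated)
31 | anti-aldol adduct: arm A as (2R,3R)-1-[(4S)-4-benzyl-2-oxooxazolidin-3-yl]-3-hydroxy-3-[4-(tert-butyldimethylsilyloxy)-3-methoxyphenyl]-1-oxopropan-2-yl on the arm-B phenol oxygen | COc1cc(cc(OC)c1O[C@H](CO[Si](C)(C)C(C)(C)C)[C@@H](O[Si](C)(C)C(C)(C)C)c1ccc(O[C@@H](C(=O)N2[C@@H](Cc3ccccc3)COC2=O)[C@H](O)c2ccc(O[Si](C)(C)C(C)(C)C)c(OC)c2)c(OC)c1)[C@@H]1OC[C@@H]2[C@H]1CO[C@H]2c1cc(OC)c(O[C@H](CO[Si](C)(C)C(C)(C)C)[C@@H](O[Si](C)(C)C(C)(C)C)c2ccc(O[Si](C)(C)C(C)(C)C)c(OC)c2)c(OC)c1 | intermediate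
32 | hexa-TBS diol: arm A as (1R,2S)-1,3-dihydroxy-1-[4-(tert-butyldimethylsilyloxy)-3-methoxyphenyl]propan-2-yl | COc1cc(cc(OC)c1O[C@H](CO[Si](C)(C)C(C)(C)C)[C@@H](O[Si](C)(C)C(C)(C)C)c1ccc(O[C@@H](CO)[C@H](O)c2ccc(O[Si](C)(C)C(C)(C)C)c(OC)c2)c(OC)c1)[C@@H]1OC[C@@H]2[C@H]1CO[C@H]2c1cc(OC)c(O[C@H](CO[Si](C)(C)C(C)(C)C)[C@@H](O[Si](C)(C)C(C)(C)C)c2ccc(O[Si](C)(C)C(C)(C)C)c(OC)c2)c(OC)c1 | intermediate
33 | CNP0316493.2 | COc1cc([C@@H](O)[C@H](CO)Oc2ccc([C@H](O)[C@@H](CO)Oc3c(OC)cc([C@@H]4OC[C@@H]5[C@H]4CO[C@H]5c4cc(OC)c(O[C@H](CO)[C@@H](O)c5ccc(O)c(OC)c5)c(OC)c4)cc3OC)cc2OC)ccc1O | target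

**Step count and risks**

Total step count: 20. Longest linear sequence: 17 steps (1–8, 10, 12–15, 17–20).

Steps most likely to fail:

1. Step 5 (proposed new method). Three processes could defeat it.
   - Hydride delivery in the anti sense at the first ketone would lock C8 in the configuration that cannot reach the exo,exo bicycle.
   - Epimerisation of C8' in the keto lactone may be slow relative to reduction, so that material stalls before the second ring closure.
   - Acid-promoted cyclodehydration of the 1,4-diketone to a furan may compete in the formic acid medium.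
   - Fallback (known chemistry): it sets out from 7 and gives up catalytic control. NaBH4 in EtOH/THF at 0 °C should reduce both ketones to the stereoisomer mixture of diethyl 2,3-bis[(4-benzyloxy-3,5-dimethoxyphenyl)(hydroxy)methyl]butanedioate F1. Catalytic TsOH in toluene at 60 °C lactonises the mixture, and the racemic exo,exo-dilactone is separated from the other diastereomers by crystallisation. Preparative HPLC on a chiral stationary phase then separates 11 from its mirror image, the (1S,2S,5S,6S)-dilactone F2. The route is rejoined at 11.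

2. Step 12 (the same reaction is used once more in step 18). The α-aryloxy oxygen, flanked by two methoxy groups, may compete for magnesium, causing loss of anti diastereocontrol or of enolate facial control. Conversion at two sites with an electron-rich aldehyde may also be incomplete.
   - Fallback: it sets out from 15 and replaces the anti aldol by a boron syn aldol followed by correction of C7. Compound 15 is alkylated with 28 (K2CO3, acetone) to the bis-imide carrying the (S)-auxiliary F3. Bu2BOTf/i-Pr2NEt (CH2Cl2, −78 → 0 °C) and then 21 give, through the Zimmerman–Traxler transition state of the boron Z-enolate, the bis syn-aldol adduct F4, which has the required C8 and the opposite C7 configuration. LiBH4 gives the threo,threo tetraol F5. MnO2 (CH2Cl2, rt) oxidises only the two benzylic carbinols to the bis(aryl ketone) diol F6. Reagent-controlled reduction with (S)-2-methyl-CBS-oxazaborolidine and BH3·SMe2 (THF, −20 °C) should give the erythro tetraol 24, where the route is rejoined.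

3. Step 7. Ionisation of the electron-rich benzylic carbinols (or of adventitious benzylic mesylates) would switch the ring closure to an SN1 path and epimerise C7/C7'. Ether formation between the two primary carbons is a second possible diversion.
   - Fallback: it sets out from 11 and never frees the benzylic hydroxyls. i-Bu2AlH (CH2Cl2, −78 °C) reduces both lactones to the bis-lactol F7 (anomer mixture). Ionic hydrogenation of the two lactol carbons with Et3SiH/BF3·OEt2 (CH2Cl2, −78 °C), through oxocarbenium ions at C9 and C9' and not at C7, should give 14 directly, where the route is rejoined; steps 6 and 7 are replaced.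

**Further compounds**

F1 | step 5 | diethyl 2,3-bis[(4-benzyloxy-3,5-dimethoxyphenyl)(hydroxy)methyl]butanedioate (mixture of stereoisomers) | CCOC(=O)C(C(O)c1cc(OC)c(OCc2ccccc2)c(OC)c1)C(C(=O)OCC)C(O)c1cc(OC)c(OCc2ccccc2)c(OC)c1
F2 | step 5 | (1S,2S,5S,6S)-2,6-bis(4-benzyloxy-3,5-dimethoxyphenyl)-3,7-dioxabicyclo[3.3.0]octane-4,8-dione (mirror image of 11) | COc1cc(cc(OC)c1OCc1ccccc1)[C@H]1OC(=O)[C@H]2[C@@H]1C(=O)O[C@@H]2c1cc(OC)c(OCc2ccccc2)c(OC)c1
F3 | step 12 | 4,4'-di-O-{2-[(4S)-4-benzyl-2-oxooxazolidin-3-yl]-2-oxoethyl}syringaresinol | COc1cc(cc(OC)c1OCC(=O)N1[C@@H](Cc2ccccc2)COC1=O)[C@@H]1OC[C@@H]2[C@H]1CO[C@H]2c1cc(OC)c(OCC(=O)N2[C@@H](Cc3ccccc3)COC2=O)c(OC)c1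
F4 | step 12 | 4,4'-bis-O-{(2S,3R)-1-[(4S)-4-benzyl-2-oxooxazolidin-3-yl]-3-hydroxy-3-[4-(tert-butyldimethylsilyloxy)-3-methoxyphenyl]-1-oxopropan-2-yl}syringaresinol (bis syn-aldol adduct) | COc1cc(cc(OC)c1O[C@H](C(=O)N1[C@@H](Cc2ccccc2)COC1=O)[C@H](O)c1ccc(O[Si](C)(C)C(C)(C)C)c(OC)c1)[C@@H]1OC[C@@H]2[C@H]1CO[C@H]2c1cc(OC)c(O[C@H](C(=O)N2[C@@H](Cc3ccccc3)COC2=O)[C@H](O)c2ccc(O[Si](C)(C)C(C)(C)C)c(OC)c2)c(OC)c1
F5 | step 12 | 4,4'-bis-O-{(1R,2R)-1,3-dihydroxy-1-[4-(tert-butyldimethylsilyloxy)-3-methoxyphenyl]propan-2-yl}syringaresinol (threo,threo tetraol) | COc1cc(cc(OC)c1O[C@H](CO)[C@H](O)c1ccc(O[Si](C)(C)C(C)(C)C)c(OC)c1)[C@@H]1OC[C@@H]2[C@H]1CO[C@H]2c1cc(OC)c(O[C@H](CO)[C@H](O)c2ccc(O[Si](C)(C)C(C)(C)C)c(OC)c2)c(OC)c1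
F6 | step 12 | 4,4'-bis-O-{(2R)-3-hydroxy-1-[4-(tert-butyldimethylsilyloxy)-3-methoxyphenyl]-1-oxopropan-2-yl}syringaresinol (bis(aryl ketone) diol) | COc1cc(cc(OC)c1O[C@H](CO)C(=O)c1ccc(O[Si](C)(C)C(C)(C)C)c(OC)c1)[C@@H]1OC[C@@H]2[C@H]1CO[C@H]2c1cc(OC)c(O[C@H](CO)C(=O)c2ccc(O[Si](C)(C)C(C)(C)C)c(OC)c2)c(OC)c1
F7 | step 7 | (1R,2R,5R,6R)-2,6-bis(4-benzyloxy-3,5-dimethoxyphenyl)-3,7-dioxabicyclo[3.3.0]octane-4,8-diol (bis-lactol, anomer mixture) | COc1cc(cc(OC)c1OCc1ccccc1)[C@@H]1OC(O)[C@@H]2[C@H]1C(O)O[C@H]2c1cc(OC)c(OCc2ccccc2)c(OC)c1
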